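**Strategy**

- Retrosynthesis: ring A is cut at the bond between the aroyl-bearing carbon and one neighbouring C–OH carbon (a Claisen bond). This re-reads the arene as a 6-aroylmethyl-4-methoxy-3,5-diprenyl-2-pyrone. The pyrone is then cut at CH2–C(=O)Ar, at O–CH3, at C3–prenyl, and across the ring into the silyl enol ether of sulcatone plus malonyl dichloride.
- Forward: ring B is bought. The 2-pyrone ring is made first (C-acylation, then lactonisation), then given the second prenyl, the O-methyl group and the aroylmethyl arm. In the last step it is opened and reclosed as benzene ring A.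
- Enabling feature: the six ring-A carbons map one to one onto the pyrone. The C–aroyl carbon is the exocyclic CH2 on C6, the two C–OH carbons are the lactone C=O carbon and C6, the two C–prenyl carbons are C3 and C5, and C–OMe is C4. Every substituent is therefore in place before the arene exists.
- Stereochemistry: none to set. The target has no stereocentre and both alkenes end in gem-dimethyl groups; the enol ether geometry is erased when the pyrone forms.

Key step: step 8

Assumption: enol ether 2 is used as the Z-rich Z/E mixture (Z drawn), since both isomers give the same pyrone, and Mg(OMe)2 is used as its commercial solution in methanol.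

**Route**

Step 1
Reactants: 1 6-methylhept-5-en-2-one (sulcatone)
Product: 2 trimethyl{[(2Z)-6-methylhepta-2,5-dien-2-yl]oxy}silane
Conditions: Me3SiCl, NaI, Et3N, MeCN, rt; pentane extraction, distillation
Reagents that add atoms: chlorotrimethylsilane, C[Si](C)(C)Cl
Why: Soft enolisation with Me3SiI made in situ and Et3N under equilibrating conditions (thermodynamic silyl enol ether formation) should favour the more substituted C2=C3 enol ether over the terminal isomer, and the isolated trisubstituted alkene is inert to these conditions.

Step 2
Reactants: 2 trimethyl{[(2Z)-6-methylhepta-2,5-dien-2-yl]oxy}silane; 3 malonyl dichloride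
Product: 5 4-hydroxy-6-methyl-5-(3-methylbut-2-en-1-yl)-2H-pyran-2-one, via acyclic diketo acid chloride 4 (not isolated)
Conditions: Et2O, −78 °C → 0 °C, N2 sweep
Reagents that add atoms: none
Why: In this malonyl dichloride/silyl enol ether pyrone annulation the nucleophilic C3 of the enol ether is C-acylated by one acyl chloride (Mukaiyama-type acylation) and the enol oxygen of the resulting diketone then closes the lactone on the second one, while ether as solvent, low temperature and the gas sweep should keep the liberated HCl from adding to the prenyl alkene.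

Step 3
Reactants: 5 4-hydroxy-6-methyl-5-(3-methylbut-2-en-1-yl)-2H-pyran-2-one; 6 1-bromo-3-methylbut-2-ene (prenyl bromide)
Product: 7 4-hydroxy-6-methyl-3,5-bis(3-methylbut-2-en-1-yl)-2H-pyran-2-one
Conditions: Pd(PPh3)4 (5 mol %), K2CO3, DMF, rt
Reagents that add atoms: none
Why: Tsuji–Trost allylation of a 4-hydroxy-2-pyrone: with C5 blocked, C3 is the only nucleophilic carbon, any O-prenyl ether is re-ionised by zerovalent palladium so material should funnel to the C–C bonded product, and the hindered soft nucleophile should attack the unsubstituted terminus of the 1,1-dimethylallyl palladium complex to give the linear prenyl group.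

Step 4
Reactants: 7 4-hydroxy-6-methyl-3,5-bis(3-methylbut-2-en-1-yl)-2H-pyran-2-one
Product: 8 4-methoxy-6-methyl-3,5-bis(3-methylbut-2-en-1-yl)-2H-pyran-2-one
Conditions: Me2SO4, K2CO3, acetone, reflux
Reagents that add atoms: dimethyl sulfate, COS(=O)(=O)OC
Why: Williamson-type O-methylation of the vinylogous acid with the hard electrophile dimethyl sulfate is the standard way to the 4-methoxy-2-pyrone rather than the 2-methoxy-4-pyranone isomer, and the fully substituted C3 disfavours C-methylation.

Step 5
Reactants: 9 3-hydroxybenzoic acid
Product: 10 3-hydroxy-N-methoxy-N-methylbenzamide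
Conditions: MeNH(OMe)·HCl, EDC·HCl, HOBt (cat.), iPr2NEt, CH2Cl2, 0 °C → rt
Reagents that add atoms: N,O-dimethylhydroxylamine hydrochloride, CNOC.Cl
Why: Carbodiimide amide coupling (EDC/HOBt), in which the amine outcompetes the free phenol for the active ester, so the Weinreb amide should form without prior protection.

Step 6
Reactants: 10 3-hydroxy-N-methoxy-N-methylbenzamide
Product: 11 3-[(tert-butyldimethylsilyl)oxy]-N-methoxy-N-methylbenzamide
Conditions: TBSCl, imidazole, DMF, rt
Reagents that add atoms: tert-butyldimethylsilyl chloride, CC(C)(C)[Si](C)(C)Cl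
Why: Standard imidazole-mediated silylation masks the acidic phenol for the organolithium step with a group removed by alkoxide or fluoride, not by acid or hydrogenolysis, so the prenyl alkenes and the later ortho-prenyl phenols are never endangered.

Step 7
Reactants: 8 4-methoxy-6-methyl-3,5-bis(3-methylbut-2-en-1-yl)-2H-pyran-2-one; 11 3-[(tert-butyldimethylsilyl)oxy]-N-methoxy-N-methylbenzamide
Product: 12 6-{2-[3-(tert-butyldimethylsilyloxy)phenyl]-2-oxoethyl}-4-methoxy-3,5-bis(3-methylbut-2-en-1-yl)-2H-pyran-2-one
Conditions: LiN(iPr)2 (2 equiv), THF, −78 °C; then 11, −78 → −30 °C; aq. NH4Cl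
Reagents that add atoms: none
Why: Vinylogous (lateral) deprotonation of the 6-methyl group, the only position acidified by the pyrone carbonyl, gives a trienolate that is acylated at the exocyclic carbon, and the Weinreb amide holds the adduct as a stable chelate until quench (Weinreb ketone synthesis), which prevents over-addition and proton transfer from the acidic product.

Step 8
Reactants: 12 6-{2-[3-(tert-butyldimethylsilyloxy)phenyl]-2-oxoethyl}-4-methoxy-3,5-bis(3-methylbut-2-en-1-yl)-2H-pyran-2-one
Product: 15 [2,6-dihydroxy-4-methoxy-3,5-bis(3-methylbut-2-en-1-yl)phenyl](3-hydroxyphenyl)methanone (target CNP0425861.0), via ring-opened methyl ester 13 (not isolated), via silyl-protected benzophenone 14 (not isolated)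
Conditions: Mg(OMe)2 (6 equiv), MeOH, reflux; cold dilute HCl to pH 3–4
Reagents that add atoms: none
Why: Methoxide adds to the lactone carbonyl (pyrone C2) and breaks the C2–O1 bond, giving methyl ester 13, whose ester and 1,3-diketone arm sit cis on the ring-derived (E) enol ether. The magnesium-chelated diketone enolate then attacks the ester carbonyl through its central carbon (the former exocyclic CH2) in an intramolecular Claisen (Dieckmann-type) condensation, a 6-exo-trig closure of the carbocycle, and loss of methoxide followed by enolisation aromatises it to ring A. The closest known reaction type is the Mg(OMe)2- or base-mediated recyclisation of 6-(2-oxoalkyl)- and 6-phenacyl-4-oxygenated 2-pyrones (masked 3,5,7-triketo esters) to acylphloroglucinols. No stereocentre is created, and the one present in 13 disappears on aromatisation. The step needs C-acylation rather than aldol closure and an intact enol ether: the only other carbon that could attack the aryl ketone, pyrone C3, is a fully substituted enol ether carbon that cannot enolise, magnesium chelation guards the diketone against retro-Claisen cleavage, and methoxide in methanol makes exchange at the methoxy-bearing carbon degenerate. The aryl silyl ether should be methanolysed in the same alkoxide medium, so acidification should release 15 directly.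

**Compound list**

1 | 6-methylhept-5-en-2-one (sulcatone) | CC(=O)CCC=C(C)C | starting material
2 | trimethyl{[(2Z)-6-methylhepta-2,5-dien-2-yl]oxy}silane | C/C(O[Si](C)(C)C)=C/CC=C(C)C | intermediate
3 | malonyl dichloride (propanedioyl dichloride) | O=C(Cl)CC(Cl)=O | starting material
4 | 4-acetyl-7-methyl-3-oxooct-6-enoyl chloride (racemic) | CC(=O)C(CC=C(C)C)C(=O)CC(Cl)=O | intermediate (not isolated)
5 | 4-hydroxy-6-methyl-5-(3-methylbut-2-en-1-yl)-2H-pyran-2-one | Cc1oc(=O)cc(O)c1CC=C(C)C | intermediate
6 | 1-bromo-3-methylbut-2-ene (prenyl bromide) | CC(C)=CCBr | starting material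
7 | 4-hydroxy-6-methyl-3,5-bis(3-methylbut-2-en-1-yl)-2H-pyran-2-one | Cc1oc(=O)c(CC=C(C)C)c(O)c1CC=C(C)C | intermediate
8 | 4-methoxy-6-methyl-3,5-bis(3-methylbut-2-en-1-yl)-2H-pyran-2-one | COc1c(CC=C(C)C)c(=O)oc(C)c1CC=C(C)C | intermediate
9 | 3-hydroxybenzoic acid | O=C(O)c1cccc(O)c1 | starting material
10 | 3-hydroxy-N-methoxy-N-methylbenzamide | CON(C)C(=O)c1cccc(O)c1 | intermediate
11 | 3-[(tert-butyldimethylsilyl)oxy]-N-methoxy-N-methylbenzamide | CON(C)C(=O)c1cccc(O[Si](C)(C)C(C)(C)C)c1 | intermediate
12 | 6-{2-[3-(tert-butyldimethylsilyloxy)phenyl]-2-oxoethyl}-4-methoxy-3,5-bis(3-methylbut-2-en-1-yl)-2H-pyran-2-one | COc1c(CC=C(C)C)c(=O)oc(CC(=O)c2cccc(O[Si](C)(C)C(C)(C)C)c2)c1CC=C(C)C | intermediate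
13 | methyl (2E)-7-[3-(tert-butyldimethylsilyloxy)phenyl]-3-methoxy-2,4-bis(3-methylbut-2-en-1-yl)-5,7-dioxohept-2-enoate (racemic at C4; ester and keto chain cis) | COC(=O)/C(CC=C(C)C)=C(OC)\C(CC=C(C)C)C(=O)CC(=O)c1cccc(O[Si](C)(C)C(C)(C)C)c1 | intermediate (not isolated)
14 | [3-(tert-butyldimethylsilyloxy)phenyl][2,6-dihydroxy-4-methoxy-3,5-bis(3-methylbut-2-en-1-yl)phenyl]methanone | COc1c(CC=C(C)C)c(O)c(C(=O)c2cccc(O[Si](C)(C)C(C)(C)C)c2)c(O)c1CC=C(C)C | intermediate (not isolated)
15 | [2,6-dihydroxy-4-methoxy-3,5-bis(3-methylbut-2-en-1-yl)phenyl](3-hydroxyphenyl)methanone (CNP0425861.0) | COc1c(CC=C(C)C)c(O)c(C(=O)c2cccc(O)c2)c(O)c1CC=C(C)C | target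

**Step count and risk**

Total steps: 8. Longest linear sequence: 6 steps (steps 1, 2, 3, 4, 7, 8 from sulcatone 1). The ring-B branch (steps 5 and 6) joins at step 7.

Steps most likely to fail:

Step 8. Opening of the hindered, electron-rich lactone by methoxide may be slow, so that retro-Claisen loss of the aroyl group from the opened diketone or simple re-lactonisation competes with the C-acylation. Silyl ether methanolysis may also lag behind the ring change. The fallback abandons the pyrone origin of ring A and builds on a bought phloroglucinol ring; it sets out from 3-hydroxybenzoic acid 9 and prenyl bromide 6 and comes back at target 15. Friedel–Crafts acylation of benzene-1,3,5-triol with 9 in P2O5–MeSO3H at about 70 °C should give (3-hydroxyphenyl)(2,4,6-trihydroxyphenyl)methanone F1. Double C-prenylation of the acylphloroglucinol ring with 6 (aqueous KOH, 0 °C) should give (3-hydroxyphenyl)[2,4,6-trihydroxy-3,5-bis(3-methylbut-2-en-1-yl)phenyl]methanone F2. Methylation with one equivalent of (trimethylsilyl)diazomethane in MeOH–toluene should then take the 4-hydroxyl, the most acidic one and the only ring-A hydroxyl not hydrogen-bonded to the carbonyl, to give 15. The modest regiocontrol of the prenylation and methylation is why this sequence is held in reserve.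

Step 3. Alkylation may go to oxygen, attack may occur at the substituted allyl terminus (a 1,1-dimethylallyl group at C3), or a second allylation may take place at C3. The fallback installs the C3 prenyl group before the pyrone exists; it sets out from prenyl bromide 6 and enol ether 2 and comes back at pyrone 7, bypassing 5. Alkylation of diethyl malonate with 6 (NaOEt, EtOH) should give diethyl 2-(3-methylbut-2-en-1-yl)propanedioate F3. Saponification (KOH, aqueous EtOH, then careful cold acidification) should give 2-(3-methylbut-2-en-1-yl)propanedioic acid F4. Neutral chlorination with 1-chloro-N,N,2-trimethylprop-1-en-1-amine in CH2Cl2 at 0 °C should give 2-(3-methylbut-2-en-1-yl)propanedioyl dichloride F5. Condensation of F5 with 2 under the conditions of step 2 should then deliver 7 directly.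

Step 2. The HCl released on lactonisation may add to the trisubstituted alkene or protodesilylate unreacted 2, and any terminal enol ether carried over from step 1 would give the isomeric 6-alkyl pyrone. The fallback builds the same pyrone through β-keto ester dianions under basic conditions only; it sets out from prenyl bromide 6 and comes back at pyrone 5. The dianion of methyl acetoacetate (NaH, then n-BuLi, THF, 0 °C) alkylated at the γ-carbon with 6 should give methyl 7-methyl-3-oxooct-6-enoate F6. A second dianion (LiN(iPr)2, 2.2 equiv, THF, −78 °C) acylated at C4 with N-methoxy-N-methylacetamide should give methyl 4-acetyl-7-methyl-3-oxooct-6-enoate F7. Cyclisation with DBU in refluxing toluene should close F7 to 5 with loss of methanol.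

**Further compounds**

F1 | step 8 | (3-hydroxyphenyl)(2,4,6-trihydroxyphenyl)methanone | O=C(c1cccc(O)c1)c1c(O)cc(O)cc1O
F2 | step 8 | (3-hydroxyphenyl)[2,4,6-trihydroxy-3,5-bis(3-methylbut-2-en-1-yl)phenyl]methanone | CC(C)=CCc1c(O)c(CC=C(C)C)c(O)c(C(=O)c2cccc(O)c2)c1O
F3 | step 3 | diethyl 2-(3-methylbut-2-en-1-yl)propanedioate | CCOC(=O)C(CC=C(C)C)C(=O)OCC
F4 | step 3 | 2-(3-methylbut-2-en-1-yl)propanedioic acid | OC(=O)C(CC=C(C)C)C(=O)O
F5 | step 3 | 2-(3-methylbut-2-en-1-yl)propanedioyl dichloride | O=C(Cl)C(CC=C(C)C)C(Cl)=O
F6 | step 2 | methyl 7-methyl-3-oxooct-6-enoate | COC(=O)CC(=O)CCC=C(C)C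
F7 | step 2 | methyl 4-acetyl-7-methyl-3-oxooct-6-enoate (racemic) | COC(=O)CC(=O)C(CC=C(C)C)C(C)=O
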